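**Retrosynthetic overview**
1. Locants: ring O1, C2 (guaiacyl), C3 (bears C9H2OH), C4 (bears ketone carbon C7'), C5H2; the target is the all-trans (2S,3R,4S) isomer. Endgame: aryl MOM removal ⇐ C7' alcohol to ketone ⇐ C2–B to C2–H with retention.
2. Key disconnection: guaiacyl–C2 and C3–C9 are cut together ⇒ guaiacyl-lithium + 2-boryl-4,5-dihydrofuran + ClCH2OSi(i-Pr)3. They are joined by an electrophile-triggered 1,2-shift of the aryl group from boron to C2.
3. Enabling feature: in the ring segment O1–C2–C3, C2 carries both O1 and the guaiacyl ring, and its neighbour C3 carries the one-carbon branch trans to the aryl group. This is the retron of an anti carbo-arylation of an O1–C2=C3 enol ether: O1 makes C3 nucleophilic and C2 cation-like, and boron on C2 hands over the aryl group.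
4. Boryl dihydrofuran ⇐ vinylic C–H borylation ⇐ lactol dehydration ⇐ Evans syn-aldol of a pentenoyl oxazolidinone with protected syringaldehyde. The aldol sets C4, which then steers C3 and C2.
5. Ring order: both arenes are bought. The oxygen ring is the only ring made (lactol, step 6); it is carried as a dihydrofuran and saturated in the key step.

Key step: step 10

Remark on the chemistry: ArS = 3,5-dimethoxy-4-(methoxymethoxy)phenyl and ArG = 3-methoxy-4-(methoxymethoxy)phenyl. The locants above are used for all intermediates. The C7' carbinol configuration is of no consequence because it is oxidised in step 12.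

Step 1
Reactants: 1 syringaldehyde (4-hydroxy-3,5-dimethoxybenzaldehyde)
Product: 2 3,5-dimethoxy-4-(methoxymethoxy)benzaldehyde
Conditions: MOMCl, i-Pr2NEt, CH2Cl2, 0 °C to rt
Reagents that add atoms: chloromethyl methyl ether (MOMCl), COCCl
Why: Williamson-type O-alkylation of the phenol with the reactive chloromethyl ether (acetal protection) masks the acidic OH against the boron enolate, LiBH4 and aryllithium chemistry to come; no stereocentre is formed.

Step 2
Reactants: 3 (R)-4-benzyl-1,3-oxazolidin-2-one; 4 pent-4-enoyl chloride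
Product: 5 (R)-4-benzyl-3-(pent-4-enoyl)-1,3-oxazolidin-2-one
Conditions: Et3N, DMAP (cat.), CH2Cl2, 0 °C to rt
Reagents that add atoms: none
Why: DMAP-catalysed N-acylation of the oxazolidinone by the acid chloride is the standard way to load the Evans auxiliary and does not touch its stereocentre.

Step 3
Reactants: 5 (R)-4-benzyl-3-(pent-4-enoyl)-1,3-oxazolidin-2-one; 2 3,5-dimethoxy-4-(methoxymethoxy)benzaldehyde
Product: 8 syn-aldol adduct (R)-4-benzyl-3-[(2R)-2-{(R)-hydroxy[ArS]methyl}pent-4-enoyl]-1,3-oxazolidin-2-one, via Z-dibutylboron enolate 6 (not isolated), via dibutylboron aldolate 7 (not isolated)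
Conditions: n-Bu2BOTf, i-Pr2NEt, CH2Cl2, −78 to 0 °C; 2, −78 to 0 °C; then pH 7 buffer, MeOH, 30% H2O2, 0 °C
Reagents that add atoms: none
Why: Evans syn-aldol reaction in which soft enolisation gives Z-enolate 6, which adds to 2 through a chair-like Zimmerman–Traxler transition state on the face left open by the benzyl group of the (R)-auxiliary, so that C4 (R in this compound, the later 4S) and the C7' carbinol (R) are set together before oxidative work-up frees 8 from aldolate 7.

Step 4
Reactants: 8 syn-aldol adduct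
Product: 9 tert-butyldimethylsilyl ether of 8, (R)-4-benzyl-3-[(2R)-2-{(R)-(tert-butyldimethylsilyloxy)[ArS]methyl}pent-4-enoyl]-1,3-oxazolidin-2-one
Conditions: TBSOTf, 2,6-lutidine, CH2Cl2, −78 to 0 °C
Reagents that add atoms: tert-butyldimethylsilyl triflate (TBSOTf), CC(C)(C)[Si](C)(C)OS(=O)(=O)C(F)(F)F
Why: Silylation of the hindered benzylic alcohol with the silyl triflate blocks retro-aldol cleavage and protects C7'–OH; no stereocentre changes.

Step 5
Reactants: 9 silyl ether
Product: 10 (2S)-2-{(R)-(tert-butyldimethylsilyloxy)[ArS]methyl}pent-4-en-1-ol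
Conditions: LiBH4, MeOH (1 equiv), THF, 0 °C
Reagents that add atoms: none
Why: Reductive removal of the auxiliary (imide reduction by LiBH4) turns the C5 carbonyl into the C5H2OH that will enter the ring, without epimerisation at C4 because the aldehyde stage is reduced at once.

Step 6
Reactants: 10 homoallylic-type alcohol
Product: 13 lactol (4S)-4-{(R)-(tert-butyldimethylsilyloxy)[ArS]methyl}tetrahydrofuran-2-ol as anomer mixture, via triol 11 (not isolated), via hydroxy aldehyde 12 (not isolated)
Conditions: OsO4 (cat.), NaIO4, 2,6-lutidine, 1,4-dioxane/H2O, rt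
Reagents that add atoms: osmium tetroxide OsO4, O=[Os](=O)(=O)=O (delivers the oxygen atom and is re-formed by NaIO4); sodium periodate NaIO4, [Na+].[O-]I(=O)(=O)=O
Why: Lemieux–Johnson oxidation (dihydroxylation to 11, periodate cleavage to 12) shortens the allyl group to the C2 aldehyde, which is trapped by C5–OH (5-exo-trig hemiacetal formation) to close the only ring that must be made; the new anomeric centre is a mixture and is erased in step 7.

Step 7
Reactants: 13 lactol
Product: 15 (3S)-3-{(R)-(tert-butyldimethylsilyloxy)[ArS]methyl}-2,3-dihydrofuran, via anomeric mesylate 14 (not isolated)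
Conditions: MsCl, Et3N (excess), CH2Cl2, −20 °C to reflux
Reagents that add atoms: none
Why: Lactol dehydration by anomeric mesylation and amine-induced elimination, the reaction type used to make glycals from 2-deoxy lactols, gives the O1–C2=C3 enol ether and leaves C4 and C7' untouched.

Step 8
Reactants: 15 dihydrofuran
Product: 16 2-[(4S)-4-{(R)-(tert-butyldimethylsilyloxy)[ArS]methyl}-4,5-dihydrofuran-2-yl]-4,4,5,5-tetramethyl-1,3,2-dioxaborolane
Conditions: [Ir(OMe)(cod)]2 (cat.), 4,4'-di-tert-butyl-2,2'-bipyridine (cat.), B2pin2, hexane, rt to 50 °C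
Reagents that add atoms: bis(pinacolato)diboron (B2pin2), CC1(C)OB(OC1(C)C)B1OC(C)(C)C(C)(C)O1
Why: Iridium-catalysed vinylic C–H borylation of a cyclic vinyl ether should go to C2 (alpha to O1) because C3 is shielded by the branched C4 and both arene C–H bonds of ArS are flanked by two ortho substituents; no stereocentre is touched.

Step 9
Reactants: 17 4-bromo-2-methoxyphenol
Product: 18 4-bromo-2-methoxy-1-(methoxymethoxy)benzene
Conditions: MOMCl, i-Pr2NEt, CH2Cl2, 0 °C to rt
Reagents that add atoms: chloromethyl methyl ether (MOMCl), COCCl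
Why: Williamson-type O-alkylation (acetal protection) removes the acidic phenol proton before halogen–lithium exchange; no stereocentre is formed.

Step 10
Reactants: 16 2-boryl-4,5-dihydrofuran; 18 4-bromo-2-methoxy-1-(methoxymethoxy)benzene; 19 (triisopropylsiloxy)methyl chloride
Product: 22 2-{(2S,3R,4S)-4-{(R)-(tert-butyldimethylsilyloxy)[ArS]methyl}-2-[ArG]-3-[(triisopropylsilyloxy)methyl]tetrahydrofuran-2-yl}-4,4,5,5-tetramethyl-1,3,2-dioxaborolane (ArG trans to the C3 branch; boron cis to it), via aryllithium 20 (not isolated), via lithium borate complex 21 (not isolated)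
Conditions: 18, n-BuLi, THF, −78 °C; 16, −78 to 0 °C; then 19, −78 °C to rt
Reagents that add atoms: none
Why: Proposed new method: bromine–lithium exchange gives aryllithium 20, which adds to the empty orbital of boron in 16 to give borate 21, an O1–C2=C3 enol ether made strongly nucleophilic at C3 by O1 and by the anionic boron on C2. C3 attacks chloromethyl ether 19 (C3–C9 bond), and the oxocarbenium character that builds up at C2 is discharged by a 1,2-shift of the guaiacyl group from boron to C2, which makes the aryl–C2 bond and leaves neutral pinacolboryl on C2. The closest known reaction type is the electrophile-induced 1,2-metallate rearrangement of alkenylboronate complexes (first half of the Zweifel olefination and its three-component variants with carbon electrophiles); new here are the cyclic alpha-alkoxyalkenyl boronate and the alkoxymethyl chloride as partners. No ring is closed, since the dihydrofuran ring is simply saturated to the tetrahydrofuran ring of the target. C3 is set by approach of 19 to the face anti to the bulky C4 side chain (3,4-trans), and C2 by the anti-periplanar course of the shift, which places aryl opposite to the new C3–C9 bond (2,3-trans) and boron where H-2 will stand. The step needs attack at C3 instead of the guaiacyl ring and migration of aryl instead of a pinacol oxygen; the first is secured by the much higher nucleophilicity of the borate-substituted enol ether, the second by the poor migratory aptitude of the chelating diol oxygens.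

Step 11
Reactants: 22 tertiary benzylic boronic ester
Product: 23 {(2S,3R,4S)-4-{(R)-hydroxy[ArS]methyl}-2-[ArG]tetrahydrofuran-3-yl}methanol
Conditions: n-Bu4NF·3H2O (excess), toluene/THF, rt to 45 °C
Reagents that add atoms: none
Why: Fluoride-promoted protodeboronation of a tertiary benzylic boronic ester proceeds by front-side protonation of the C–B bond of the fluoroborate (retention), so H-2 takes the place of boron and the 2,3-trans relation is kept, while the same fluoride cleaves both silyl ethers.

Step 12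
Reactants: 23 diol
Product: 24 [(3S,4R,5S)-4-(hydroxymethyl)-5-[ArG]tetrahydrofuran-3-yl][ArS]methanone, the (2S,3R,4S) ketone in the locants used here
Conditions: activated MnO2 (excess), CH2Cl2, rt
Reagents that add atoms: none
Why: Chemoselective heterogeneous MnO2 oxidation takes the electron-rich benzylic C7' alcohol to the aryl ketone and leaves the non-activated primary C9–OH alone; C4 already has the trans configuration that is preferred next to the new ketone.

Step 13
Reactants: 24 bis-MOM ketone
Product: 25 target, [(3S,4R,5S)-5-(4-hydroxy-3-methoxyphenyl)-4-(hydroxymethyl)tetrahydrofuran-3-yl](4-hydroxy-3,5-dimethoxyphenyl)methanone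
Conditions: 2 M HCl (aq, substoichiometric), THF, 40 °C
Reagents that add atoms: none
Why: Acid-catalysed acetal hydrolysis frees both phenols, and because the all-trans array is the thermodynamic one, any reversible ionisation of the para-hydroxybenzylic C2–O1 bond or enolisation at C4 should return the same isomer.

**Compound list**
1 | syringaldehyde | COc1cc(C=O)cc(OC)c1O | starting material
2 | 3,5-dimethoxy-4-(methoxymethoxy)benzaldehyde | COCOc1c(OC)cc(C=O)cc1OC | intermediate
3 | (R)-4-benzyl-1,3-oxazolidin-2-one | O=C1N[C@H](Cc2ccccc2)CO1 | starting material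
4 | pent-4-enoyl chloride | C=CCCC(=O)Cl | starting material
5 | (R)-4-benzyl-3-(pent-4-enoyl)-1,3-oxazolidin-2-one | C=CCCC(=O)N1[C@H](Cc2ccccc2)COC1=O | intermediate
6 | Z-dibutylboron enolate of 5 | CCCCB(CCCC)O/C(=C\CC=C)N1[C@H](Cc2ccccc2)COC1=O | intermediate
7 | dibutylboron aldolate of 8 | O=C(N1[C@H](Cc2ccccc2)COC1=O)[C@@H]([C@@H](OB(CCCC)CCCC)c1cc(OC)c(OCOC)c(OC)c1)CC=C | intermediate
8 | syn-aldol adduct (2R, carbinol R, auxiliary R) | O=C(N1[C@H](Cc2ccccc2)COC1=O)[C@@H]([C@@H](O)c1cc(OC)c(OCOC)c(OC)c1)CC=C | intermediate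
9 | TBS ether of 8 | O=C(N1[C@H](Cc2ccccc2)COC1=O)[C@@H]([C@@H](O[Si](C)(C)C(C)(C)C)c1cc(OC)c(OCOC)c(OC)c1)CC=C | intermediate
10 | (2S)-2-{(R)-(TBSO)[ArS]methyl}pent-4-en-1-ol | OC[C@@H]([C@@H](O[Si](C)(C)C(C)(C)C)c1cc(OC)c(OCOC)c(OC)c1)CC=C | intermediate
11 | (4S)-4-{(R)-(TBSO)[ArS]methyl}pentane-1,2,5-triol (mixture at C2 of the chain) | OC[C@@H]([C@@H](O[Si](C)(C)C(C)(C)C)c1cc(OC)c(OCOC)c(OC)c1)CC(O)CO | intermediate
12 | (3S)-4-hydroxy-3-{(R)-(TBSO)[ArS]methyl}butanal | OC[C@@H]([C@@H](O[Si](C)(C)C(C)(C)C)c1cc(OC)c(OCOC)c(OC)c1)CC=O | intermediate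
13 | (4S)-4-{(R)-(TBSO)[ArS]methyl}tetrahydrofuran-2-ol (anomer mixture) | O1C[C@@H]([C@@H](O[Si](C)(C)C(C)(C)C)c2cc(OC)c(OCOC)c(OC)c2)CC1O | intermediate
14 | anomeric mesylate of 13 | O1C[C@@H]([C@@H](O[Si](C)(C)C(C)(C)C)c2cc(OC)c(OCOC)c(OC)c2)CC1OS(C)(=O)=O | intermediate
15 | (3S)-3-{(R)-(TBSO)[ArS]methyl}-2,3-dihydrofuran | O1C[C@@H]([C@@H](O[Si](C)(C)C(C)(C)C)c2cc(OC)c(OCOC)c(OC)c2)C=C1 | intermediate
16 | pinacol (4S)-4-{(R)-(TBSO)[ArS]methyl}-4,5-dihydrofuran-2-ylboronate | O1C[C@@H]([C@@H](O[Si](C)(C)C(C)(C)C)c2cc(OC)c(OCOC)c(OC)c2)C=C1B3OC(C)(C)C(C)(C)O3 | intermediate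
17 | 4-bromo-2-methoxyphenol | COc1cc(Br)ccc1O | starting material
18 | 4-bromo-2-methoxy-1-(methoxymethoxy)benzene | COCOc1ccc(Br)cc1OC | intermediate
19 | (triisopropylsiloxy)methyl chloride | ClCO[Si](C(C)C)(C(C)C)C(C)C | starting material
20 | [3-methoxy-4-(methoxymethoxy)phenyl]lithium | [Li]c1ccc(OCOC)c(OC)c1 | intermediate
21 | lithium aryl(dihydrofuranyl)(pinacolato)borate | [Li+].O1C[C@@H]([C@@H](O[Si](C)(C)C(C)(C)C)c2cc(OC)c(OCOC)c(OC)c2)C=C1[B-]3(c4ccc(OCOC)c(OC)c4)OC(C)(C)C(C)(C)O3 | intermediate
22 | (2S,3R,4S)-2-aryl-2-boryl-3-(TIPSOCH2)-4-[(R)-CH(OTBS)ArS]tetrahydrofuran | COCOc1ccc(cc1OC)[C@@]2(B3OC(C)(C)C(C)(C)O3)OC[C@@H]([C@@H](O[Si](C)(C)C(C)(C)C)c4cc(OC)c(OCOC)c(OC)c4)[C@@H]2CO[Si](C(C)C)(C(C)C)C(C)C | intermediate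
23 | (2S,3R,4S)-diol with (R)-C7' carbinol | COCOc1ccc(cc1OC)[C@H]2OC[C@@H]([C@@H](O)c3cc(OC)c(OCOC)c(OC)c3)[C@@H]2CO | intermediate
24 | (2S,3R,4S)-bis-MOM ketone | COCOc1ccc(cc1OC)[C@H]2OC[C@@H](C(=O)c3cc(OC)c(OCOC)c(OC)c3)[C@@H]2CO | intermediate
25 | CNP0169680.1 | COc1cc([C@H]2OC[C@@H](C(=O)c3cc(OC)c(O)c(OC)c3)[C@@H]2CO)ccc1O | target

**Step count and risks**
Total step count: 13. Longest linear sequence: 11 steps (steps 1, 3 to 8 and 10 to 13).

Steps most likely to fail:

1. Step 10 (the proposed new method). Four things may go wrong: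
   - alkylation of the guaiacyl ring or of a pinacol oxygen in place of C3;
   - loss of the anti course of the shift if the oxocarbenium stage lives too long;
   - ring opening of the borate by expulsion of O1;
   - simple protonation of the enol ether.

   The fallback uses known chemistry: lactone enolate alkylation, then substitution of a 2-sulfonyl cyclic ether by an arylzinc reagent through the oxocarbenium ion. It sets out from lactol 13 and comes back at diol 23. Oxidation of 13 with n-Pr4N[RuO4] (cat.) and N-methylmorpholine N-oxide gives the gamma-lactone F1. Deprotonation with LiN(i-Pr)2 and alkylation with 19 anti to the C4 side chain gives the trans-disubstituted lactone F2. Reduction with i-Bu2AlH at −78 °C gives the lactol F3, and PhSO2H with CaCl2 gives the 2-(phenylsulfonyl) ether F4. Aryllithium 20 and ZnBr2 give the arylzinc bromide F5. F5 replaces the sulfonyl group of F4 from the face anti to the C3 branch to give the bis-silyl ether F6. Cleavage with n-Bu4NF then gives 23.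

2. Step 11. Three things may go wrong:
   - slow C–B cleavage, because the electron-rich aryl group and O1 poorly support negative charge at C2;
   - partial loss of retention;
   - base-induced silyl migration before the boron is lost.

   The fallback replaces protonolysis by an oxidation, reduction and etherification sequence. It sets out from 22 and comes back at 23. Oxidation of the C–B bond with NaBO3·4H2O gives, as the open form of the C2 hemiketal, the gamma-hydroxy aryl ketone F7. Corey–Bakshi–Shibata reduction with the methyl oxazaborolidine (enantiomer chosen for the required C2 configuration) and BH3·SMe2 gives the (S)-benzylic 1,4-diol F8. Selective sulfonylation of the primary C5–OH with TsCl in pyridine gives the monotosylate F9. NaH closes the ring by a 5-exo-tet Williamson etherification, with the C2 configuration kept, to give the bis-silyl ether F6. Cleavage with n-Bu4NF then gives 23.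

3. Step 8. Three things may go wrong:
   - borylation at C3;
   - iridium-catalysed hydroboration of the enol ether by the borane that is released;
   - acid-type hydrolysis of the enol ether on isolation.

   The fallback replaces C–H activation by deprotonation. It sets out from 15 and comes back at 16. Treatment of 15 with t-BuLi in THF (−78 to 0 °C) removes the vinylic C2–H to give the 2-lithio-4,5-dihydrofuran F10. Quenching with 2-isopropoxy-4,4,5,5-tetramethyl-1,3,2-dioxaborolane gives 16.

**Further compounds**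
F1 | step 10 | (4S)-4-{(R)-(TBSO)[ArS]methyl}dihydrofuran-2(3H)-one | O1C[C@@H]([C@@H](O[Si](C)(C)C(C)(C)C)c2cc(OC)c(OCOC)c(OC)c2)CC1=O
F2 | step 10 | (3R,4S)-4-{(R)-(TBSO)[ArS]methyl}-3-[(triisopropylsilyloxy)methyl]dihydrofuran-2(3H)-one | O1C[C@@H]([C@@H](O[Si](C)(C)C(C)(C)C)c2cc(OC)c(OCOC)c(OC)c2)[C@H](CO[Si](C(C)C)(C(C)C)C(C)C)C1=O
F3 | step 10 | lactol from F2 (anomer mixture, 3R,4S) | O1C[C@@H]([C@@H](O[Si](C)(C)C(C)(C)C)c2cc(OC)c(OCOC)c(OC)c2)[C@H](CO[Si](C(C)C)(C(C)C)C(C)C)C1O
F4 | step 10 | 2-(phenylsulfonyl)tetrahydrofuran from F3 (mixture at C2, 3R,4S) | O1C[C@@H]([C@@H](O[Si](C)(C)C(C)(C)C)c2cc(OC)c(OCOC)c(OC)c2)[C@H](CO[Si](C(C)C)(C(C)C)C(C)C)C1S(=O)(=O)c3ccccc3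
F5 | step 10 | [3-methoxy-4-(methoxymethoxy)phenyl]zinc bromide | Br[Zn]c1ccc(OCOC)c(OC)c1
F6 | step 10 | (2S,3R,4S)-bis-silyl ether of 23 (C9–OTIPS, C7'–OTBS) | COCOc1ccc(cc1OC)[C@H]2OC[C@@H]([C@@H](O[Si](C)(C)C(C)(C)C)c3cc(OC)c(OCOC)c(OC)c3)[C@@H]2CO[Si](C(C)C)(C(C)C)C(C)C
F7 | step 11 | gamma-hydroxy aryl ketone (C3, C4 and C7' as in 22) | COCOc1ccc(cc1OC)C(=O)[C@@H](CO[Si](C(C)C)(C(C)C)C(C)C)[C@@H](CO)[C@@H](O[Si](C)(C)C(C)(C)C)c1cc(OC)c(OCOC)c(OC)c1
F8 | step 11 | 1,4-diol with (S)-benzylic carbinol at C2 | COCOc1ccc(cc1OC)[C@@H](O)[C@@H](CO[Si](C(C)C)(C(C)C)C(C)C)[C@@H](CO)[C@@H](O[Si](C)(C)C(C)(C)C)c1cc(OC)c(OCOC)c(OC)c1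
F9 | step 11 | C5 monotosylate of F8 | COCOc1ccc(cc1OC)[C@@H](O)[C@@H](CO[Si](C(C)C)(C(C)C)C(C)C)[C@@H](COS(=O)(=O)c1ccc(C)cc1)[C@@H](O[Si](C)(C)C(C)(C)C)c1cc(OC)c(OCOC)c(OC)c1
F10 | step 8 | (4S)-4-{(R)-(TBSO)[ArS]methyl}-4,5-dihydrofuran-2-yllithium | O1C[C@@H]([C@@H](O[Si](C)(C)C(C)(C)C)c2cc(OC)c(OCOC)c(OC)c2)C=C1[Li]
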